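**Retrosynthetic overview**
- Target 12 comes from triol 10 by methylation of the one hydroxyl para to the benzoyl group (the C4 OH); the two ortho hydroxyls are flanked by the ketone and hydrogen-bonded to it.
- 10 comes from the open-chain triketo ester 8 by Claisen ring closure, chain C6 onto ester C1. The strategy rests on the hexasubstituted benzene ring: oxygen on C2, C4 and C6 alternates with carbon on C1 (benzoyl), C3 and C5 (prenyl), which is the pattern of a folded, benzoyl-started tetraketide. Both prenyl groups already sit on the chain, and there is no stereocentre.
- 8 comes from diketo ester 6 and methyl benzoate (C6–C7, trianion aroylation); 6 from keto ester 4 and a Weinreb acetamide (C4–C5, dianion acylation); 4 from methyl acetoacetate by α- then γ-prenylation. Every acyl donor is non-enolisable or only weakly acidic, so no enolate has to attack an acidic β-keto diester.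
- Ring order: only one ring is formed, the phloroglucinol ring in step 5; the phenyl ring is bought with methyl benzoate.

Key step: step 5

Remark: the target has no stereocentre, so no enantiomer question arises; 3, 4, 6 and 8 are used as racemic, epimeric and keto–enol mixtures because their sp3 centres become sp2 in step 5, and metal enolates, polyanions and tetrahedral adducts are treated as the reacting forms of the numbered compounds and are not numbered.

**Route**

Step 1
Reactants: 1 methyl acetoacetate (slight excess); 2 prenyl bromide
Product: 3 methyl 2-acetyl-5-methylhex-4-enoate (racemic)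
Conditions: K2CO3 (1.5 equiv), acetone, reflux
Reagents that add atoms: prenyl bromide, CC(C)=CCBr
Why: Acetoacetic ester alkylation, C-alkylation of the potassium enolate by a reactive allylic bromide; the slight excess of 1 should limit dialkylation, and the new C2 centre is racemic and is erased in step 5.

Step 2
Reactants: 3 methyl 2-acetyl-5-methylhex-4-enoate; 2 prenyl bromide
Product: 4 methyl 7-methyl-2-(3-methylbut-2-en-1-yl)-3-oxooct-6-enoate (racemic)
Conditions: LDA (2.2 equiv), THF, –78 to 0 °C; then 2, 0 °C to rt; cold 1 M HCl
Reagents that add atoms: prenyl bromide, CC(C)=CCBr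
Why: Weiler dianion γ-alkylation: after C2 is ionised the second deprotonation can only occur at the acetyl methyl, and this more basic terminal carbanion should be alkylated in preference to the stabilised C2 enolate.

Step 3
Reactants: 4 methyl 7-methyl-2-(3-methylbut-2-en-1-yl)-3-oxooct-6-enoate; 5 N-methoxy-N-methylacetamide
Product: 6 methyl 2,4-bis(3-methylbut-2-en-1-yl)-3,5-dioxohexanoate (epimer and enol mixture)
Conditions: LDA (2.3 equiv), THF, –78 to 0 °C; then 5, –78 to 0 °C; cold 1 M HCl
Reagents that add atoms: N-methoxy-N-methylacetamide, CC(=O)N(C)OC
Why: γ-Acylation of a 2,4-dialkylated β-keto ester dianion with a Weinreb amide (Huckin–Weiler type), in which the chelated tetrahedral adduct prevents over-addition; the new C4 centre forms without control and is erased in step 5.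

Step 4
Reactants: 6 methyl 2,4-bis(3-methylbut-2-en-1-yl)-3,5-dioxohexanoate; 7 methyl benzoate
Product: 8 methyl 2,4-bis(3-methylbut-2-en-1-yl)-3,5,7-trioxo-7-phenylheptanoate (epimer and enol mixture)
Conditions: LDA (4.2 equiv), THF, –78 to 0 °C; then 7 (1.0 equiv), –78 to 0 °C; poured into cold 1 M HCl
Reagents that add atoms: methyl benzoate, COC(=O)c1ccccc1
Why: Harris-type terminal aroylation of a 3,5-diketo ester trianion with a non-enolisable ester: once C2 and C4 are ionised only the C6 methyl can be deprotonated, the ester group is deactivated as its enolate, and the fourth equivalent of base ionises the new C6 methylene and pulls the condensation to 8.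

Step 5
Reactants: 8 methyl 2,4-bis(3-methylbut-2-en-1-yl)-3,5,7-trioxo-7-phenylheptanoate
Product: 10 2,4,6-trihydroxy-3,5-bis(3-methylbut-2-en-1-yl)benzophenone, via 2-benzoyl-4,6-bis(3-methylbut-2-enyl)cyclohexane-1,3,5-trione 9 (not isolated)
Conditions: Mg(OMe)2 (5 equiv), MeOH, rt to reflux; then cold dilute HCl, rapid extraction
Reagents that add atoms: none
Why: Magnesium binds the C5/C7 β-diketonate and folds the chain; the C6 carbon of this enolate adds to the C1 ester carbonyl, methoxide leaves, and the 2-benzoylcyclohexane-1,3,5-trione 9 enolises to phloroglucinol 10, which is withdrawn from all equilibria as its magnesium phenolate. The closest known reaction is the magnesium methoxide or alkali-promoted Claisen (Dieckmann-type) cyclisation of 7-aryl-3,5,7-triketo esters to 2,4,6-trihydroxybenzophenones. The one ring, the central benzene ring with the new bond between chain C1 and C6, closes by 6-exo-trig attack at the ester carbonyl, which is allowed for both enol-endo and enol-exo geometries. No stereocentre is created, and the two uncontrolled centres C2 and C4 of 8 become sp2 on aromatisation. The selectivity needed is Claisen over aldol closure (C2 onto the C7 ketone): C2 carries a prenyl group, so an aldol adduct would have a quaternary C2, could not aromatise and would stay reversible, and the conjugated aryl ketone is the weaker electrophile, so material should drain through the irreversible Claisen channel. Retro-Claisen methanolysis of the 2-alkyl-1,3-diketone units should be held back because magnesium keeps the carbonyls as chelated enolates and no free alkali alkoxide is present; the methyl ester in methanol makes ester exchange degenerate.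

Step 6
Reactants: 10 2,4,6-trihydroxy-3,5-bis(3-methylbut-2-en-1-yl)benzophenone; 11 dimethyl sulfate
Product: 12 2,6-dihydroxy-4-methoxy-3,5-bis(3-methylbut-2-en-1-yl)benzophenone (target)
Conditions: Me2SO4 (1.05 equiv), K2CO3 (1.1 equiv), acetone, 0 °C to rt
Reagents that add atoms: dimethyl sulfate, COS(=O)(=O)OC
Why: Williamson-type O-methylation: the C4 hydroxyl para to the benzoyl group is the most acidic and not hydrogen-bonded to the ketone, so with one equivalent of weak base and of a hard methylating agent its phenoxide should form and react at oxygen.

**Compound list**
1 | methyl acetoacetate | COC(=O)CC(C)=O | starting material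
2 | prenyl bromide (1-bromo-3-methylbut-2-ene) | CC(C)=CCBr | starting material
3 | methyl 2-acetyl-5-methylhex-4-enoate (racemic) | COC(=O)C(CC=C(C)C)C(C)=O | intermediate
4 | methyl 7-methyl-2-(3-methylbut-2-en-1-yl)-3-oxooct-6-enoate (racemic) | COC(=O)C(CC=C(C)C)C(=O)CCC=C(C)C | intermediate
5 | N-methoxy-N-methylacetamide | CC(=O)N(C)OC | starting material
6 | methyl 2,4-bis(3-methylbut-2-en-1-yl)-3,5-dioxohexanoate (epimer mixture) | COC(=O)C(CC=C(C)C)C(=O)C(CC=C(C)C)C(C)=O | intermediate
7 | methyl benzoate | COC(=O)c1ccccc1 | starting material
8 | methyl 2,4-bis(3-methylbut-2-en-1-yl)-3,5,7-trioxo-7-phenylheptanoate (epimer mixture) | COC(=O)C(CC=C(C)C)C(=O)C(CC=C(C)C)C(=O)CC(=O)c1ccccc1 | intermediate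
9 | 2-benzoyl-4,6-bis(3-methylbut-2-en-1-yl)cyclohexane-1,3,5-trione (not isolated) | O=C(c1ccccc1)C1C(=O)C(CC=C(C)C)C(=O)C(CC=C(C)C)C1=O | intermediate
10 | 2,4,6-trihydroxy-3,5-bis(3-methylbut-2-en-1-yl)benzophenone | O=C(c1ccccc1)c1c(O)c(CC=C(C)C)c(O)c(CC=C(C)C)c1O | intermediate
11 | dimethyl sulfate | COS(=O)(=O)OC | starting material
12 | 2,6-dihydroxy-4-methoxy-3,5-bis(3-methylbut-2-en-1-yl)benzophenone | COc1c(CC=C(C)C)c(O)c(C(=O)c2ccccc2)c(O)c1CC=C(C)C | target

**Step count and risk**
Total step count: 6. Longest linear sequence: 6 steps (1 to 12 through 3, 4, 6, 8 and 10).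

Steps most likely to fail:

1. Step 5 (key ring closure). Methoxide-induced retro-Claisen fragmentation of the 2-alkylated β-diketone units, or slow attack at the hindered α-branched ester with diversion into reversible aldol closure or pyrone formation on work-up, may outrun the Claisen closure. Fallback (classical late prenylation): it sets out from prenyl bromide 2. Purchased 2,4,6-trihydroxybenzophenone F1 is C-prenylated twice with 2 (about 2.2 equiv) in aqueous KOH at 0 °C (or DBU in THF). The 3,5-diprenyl compound is separated by chromatography from mono- and geminally diprenylated material. The fallback comes back to the route at 10.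

2. Step 4 (trianion benzoylation). Incomplete ionisation at the two tertiary carbons, proton transfer from the more acidic product to unreacted trianion, or premature cyclisation of the product polyanion may stall or divert the aroylation. Fallback (masked benzoylacetyl donor, no trianion): it sets out from 4. Purchased ethyl benzoylacetate F2 is ketalised with ethylene glycol (TsOH, toluene, Dean–Stark) to ethyl 2-(2-phenyl-1,3-dioxolan-2-yl)acetate F3. The dianion of 4 (LDA, THF, as in step 3) is acylated at C4 with F3 to give methyl 2,4-bis(3-methylbut-2-en-1-yl)-3,5-dioxo-6-(2-phenyl-1,3-dioxolan-2-yl)hexanoate F4. Removal of the dioxolane with PPTS in wet acetone (or cold dilute HCl in THF) comes back to the route at 8.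

3. Step 6 (monomethylation). Loss of regiocontrol by methylation of an ortho hydroxyl, double methylation, or C-methylation at C3/C5 with dearomatisation of the electron-rich ring may erode the yield. Fallback (no phenoxide generated): it sets out from 10 and leads directly to 12 by Mitsunobu methylation (MeOH 1.1 equiv, PPh3, DIAD, THF, 0 °C). The alkoxyphosphonium betaine is protonated and consumed only by the most acidic, non-chelated C4 hydroxyl, and C-alkylation is not expected under these neutral conditions.

Further compounds
F1 | step 5 | 2,4,6-trihydroxybenzophenone (purchased) | O=C(c1ccccc1)c1c(O)cc(O)cc1O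
F2 | step 4 | ethyl benzoylacetate (purchased) | CCOC(=O)CC(=O)c1ccccc1
F3 | step 4 | ethyl 2-(2-phenyl-1,3-dioxolan-2-yl)acetate | CCOC(=O)CC1(c2ccccc2)OCCO1
F4 | step 4 | methyl 2,4-bis(3-methylbut-2-en-1-yl)-3,5-dioxo-6-(2-phenyl-1,3-dioxolan-2-yl)hexanoate | COC(=O)C(CC=C(C)C)C(=O)C(CC=C(C)C)C(=O)CC1(c2ccccc2)OCCO1
F0 | step 6 | none | none
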